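Ring A (C1–C4, C4a, C8a; decalin numbering) is closed last through the C4–C4a bond, by an amine-catalysed aldol condensation of a methyl ketone side chain onto the C4a carbonyl of a monocyclic precursor. C4a is the only hydrogen-bearing carbon between the quaternary centres C5 and C8a. As a ketone it first serves to build both of them by enolate chemistry; the key step then turns it into the β-carbon of an enone, which is later reduced to the trans ring fusion. The precursor is a 2,2,6,6-tetrasubstituted cyclohexanone that already carries four of the five stereocentres, the arylmethyl group and the methyl ketone chain.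

Key step: step 9

Numbering and abbreviation: bicyclic compounds use the decalin numbering of the target: C1 (CH bearing the propanoic acid chain), C2 (isopropylidene carbon), C3, C4, C4a (ring-fusion CH), C5 (C with methyl and arylmethyl), C6 (CHMe), C7, C8, C8a (C with methyl). Ar* = 2-(tert-butyldimethylsilyloxy)-5-methoxy-3-methylphenyl.

Remark: the sense of induction of the amine auxiliary (step 4) and of the copper ligand (step 7) is assigned by analogy with the parent 2-methylcyclohexanone and cyclohex-2-enone cases; the other enantiomer of amine or ligand is used if the sense turns out reversed.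

Step 1
Reactants: 1 4-methoxy-2,6-dimethylphenol
Product: 2 tert-butyl(4-methoxy-2,6-dimethylphenoxy)dimethylsilane
Conditions: TBSCl, imidazole, DMF, 50 °C
Reagents that add atoms: tert-butyldimethylsilyl chloride, C[Si](C)(Cl)C(C)(C)C
Why: Silyl ether formation (Corey silylation) masks the phenol for the radical bromination and the later enolate alkylations.

Step 2
Reactants: 2 tert-butyl(4-methoxy-2,6-dimethylphenoxy)dimethylsilane
Product: 3 [2-(bromomethyl)-4-methoxy-6-methylphenoxy](tert-butyl)dimethylsilane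
Conditions: NBS (1.0 equiv), AIBN (cat.), PhCF3, 80 °C
Reagents that add atoms: N-bromosuccinimide, O=C1CCC(=O)N1Br
Why: Wohl–Ziegler benzylic bromination; the two methyl groups are equivalent, so mono-bromination gives a single bromide, and radical-chain conditions in a non-polar solvent should disfavour ring bromination.

Step 3
Reactants: 4 methyl 4-oxobutanoate
Product: 5 methyl (4E)-6-oxohept-4-enoate
Conditions: Ph3P=CHC(O)CH3, CH2Cl2, rt
Reagents that add atoms: 1-(triphenylphosphoranylidene)propan-2-one, CC(=O)C=P(c1ccccc1)(c1ccccc1)c1ccccc1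
Why: Wittig olefination with a stabilised ylide should give the E-enone needed as Michael acceptor.

Step 4
Reactants: 6 2-methylcyclohexanone (racemic); 5 methyl (4E)-6-oxohept-4-enoate
Product: 9 methyl (4R)-4-[(1S)-1-methyl-2-oxocyclohexyl]-6-oxoheptanoate, via imine 7 (not isolated), via adduct imine 8 (not isolated)
Conditions: i) (R)-1-phenylethylamine, TsOH (cat.), toluene, 110 °C (Dean–Stark); ii) 5, neat, 40 °C; iii) 10% aq. AcOH, rt
Reagents that add atoms: water, O
Why: Deracemising imine Michael addition (d'Angelo, aza-ene type): the more substituted secondary enamine tautomer of 7 adds to the E-enone through a compact cyclic transition state on the face remote from the auxiliary phenyl group, which should set the quaternary centre (S) and, by the synclinal approach known from Robinson annulations with β-substituted enones, the adjacent CH centre (R, later 1,8a-cis).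

Step 5
Reactants: 9 methyl (4R)-4-[(1S)-1-methyl-2-oxocyclohexyl]-6-oxoheptanoate
Product: 10 methyl (4R)-4-[(1S)-1-methyl-2-oxocyclohexyl]-5-(2-methyl-1,3-dioxolan-2-yl)pentanoate
Conditions: ethylene glycol (1.2 equiv), PPTS (cat.), benzene, 80 °C (Dean–Stark)
Reagents that add atoms: ethane-1,2-diol, OCCO
Why: Chemoselective ketalisation; the unhindered methyl ketone should react well before the α-quaternary ring ketone.

Step 6
Reactants: 10 methyl (4R)-4-[(1S)-1-methyl-2-oxocyclohexyl]-5-(2-methyl-1,3-dioxolan-2-yl)pentanoate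
Product: 11 methyl (4R)-4-[(1S)-1-methyl-2-oxocyclohex-3-en-1-yl]-5-(2-methyl-1,3-dioxolan-2-yl)pentanoate
Conditions: IBX (2 equiv), DMSO/PhF, 70 °C
Reagents that add atoms: none
Why: IBX α,β-dehydrogenation of a ketone; only the CH2–CH2 side can be desaturated because the other α-carbon is quaternary.

Step 7
Reactants: 11 methyl (4R)-4-[(1S)-1-methyl-2-oxocyclohex-3-en-1-yl]-5-(2-methyl-1,3-dioxolan-2-yl)pentanoate; 3 [2-(bromomethyl)-4-methoxy-6-methylphenoxy](tert-butyl)dimethylsilane
Product: 13 methyl (4R)-4-[(1S,3R,4S)-3-(Ar*-methyl)-1,4-dimethyl-2-oxocyclohexyl]-5-(2-methyl-1,3-dioxolan-2-yl)pentanoate, via zinc enolate 12 (not isolated)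
Conditions: Me2Zn, Cu(OTf)2 (2 mol %), (S,R,R)-binaphthyl bis(1-phenylethyl)phosphoramidite (4 mol %), toluene, −30 °C; then 3, HMPA, 0 °C → rt
Reagents that add atoms: dimethylzinc, C[Zn]C
Why: Copper-catalysed asymmetric conjugate addition (Feringa type) sets the methyl-bearing centre (ring C4, later C6) under catalyst control, and the zinc enolate is alkylated in situ by bromide 3, expected trans to the new methyl; this α-centre is re-enolised in step 8.

Step 8
Reactants: 13 methyl (4R)-4-[(1S,3R,4S)-3-(Ar*-methyl)-1,4-dimethyl-2-oxocyclohexyl]-5-(2-methyl-1,3-dioxolan-2-yl)pentanoate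
Product: 15 methyl (4R)-4-[(1S,3S,4S)-3-(Ar*-methyl)-1,3,4-trimethyl-2-oxocyclohexyl]-6-oxoheptanoate, via methylated ketal 14 (not isolated)
Conditions: LDA, THF/DMPU, −78 → 0 °C; MeI, −78 → −20 °C; then 1 M HCl, THF, rt
Reagents that add atoms: iodomethane, CI; water, O
Why: Enolate C-methylation followed by acetal hydrolysis: only ring C3 is enolisable, and methyl iodide should enter anti to the adjacent pseudoaxial C4 methyl (1,2-induction as in 2,3-dialkylcyclohexanone enolates) and anti to the bulky chain on C1, which sets the second quaternary centre with the arylmethyl group cis to the C4 methyl.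

Step 9
Reactants: 15 methyl (4R)-4-[(1S,3S,4S)-3-(Ar*-methyl)-1,3,4-trimethyl-2-oxocyclohexyl]-6-oxoheptanoate
Product: 18 methyl 3-[(1R,5S,6S,8aS)-5-(Ar*-methyl)-5,6,8a-trimethyl-3-oxo-1,2,3,5,6,7,8,8a-octahydronaphthalen-1-yl]propanoate, via enamine 16 (not isolated), via aldol adduct 17 (not isolated)
Conditions: pyrrolidine (0.5 equiv), AcOH (0.5 equiv), toluene, 110 °C (Dean–Stark)
Reagents that add atoms: none
Why: Pyrrolidine converts the methyl ketone into its less substituted enamine, whose terminal carbon (future C4) adds to the C4a carbonyl in a 6-(enolendo)-exo-trig closure; loss of water and hydrolysis give the enone, i.e. a Robinson-type intramolecular aldol condensation under enamine catalysis. The C4a ketone has no α-hydrogen and the internal enamine could only form a four-membered ring, so this is the only productive closure. No new stereocentre results, since C4a becomes sp2 and is set in step 11. The amine/acetic acid buffer avoids alkoxide, which could close the ε-keto ester to an acetylcyclopentanone, and strong acid, which could drive Friedel–Crafts attack of the electron-rich arene on C4a. The difficulty is a carbonyl flanked by two quaternary carbons; dehydration with water removal is relied on to pull the unfavourable aldol equilibrium forward.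

Step 10
Reactants: 18 methyl 3-[(1R,5S,6S,8aS)-5-(Ar*-methyl)-5,6,8a-trimethyl-3-oxo-1,2,3,5,6,7,8,8a-octahydronaphthalen-1-yl]propanoate
Product: 19 methyl 3-[(1R,2S,5S,6S,8aS)-5-(Ar*-methyl)-2-(2-hydroxypropan-2-yl)-5,6,8a-trimethyl-3-oxo-1,2,3,5,6,7,8,8a-octahydronaphthalen-1-yl]propanoate
Conditions: LDA, THF, −78 °C; acetone, −78 °C; sat. aq. NH4Cl
Reagents that add atoms: acetone, CC(C)=O
Why: Directed aldol addition: kinetic α′-deprotonation at C2 is the only enolisation open to the enone (both γ-carbons are quaternary), acetone is expected to add trans to the C1 chain, and this centre is removed again in step 12.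

Step 11
Reactants: 19 methyl 3-[(1R,2S,5S,6S,8aS)-5-(Ar*-methyl)-2-(2-hydroxypropan-2-yl)-5,6,8a-trimethyl-3-oxo-1,2,3,5,6,7,8,8a-octahydronaphthalen-1-yl]propanoate
Product: 20 methyl 3-[(1R,2S,4aR,5S,6S,8aS)-5-(Ar*-methyl)-2-(2-hydroxypropan-2-yl)-5,6,8a-trimethyl-3-oxodecahydronaphthalen-1-yl]propanoate
Conditions: Li (2.5 equiv), NH3(l)/THF, −78 °C, 15 min; NH4Cl
Reagents that add atoms: none
Why: Dissolving-metal (Birch-type) enone reduction: axial protonation of the β-carbon C4a (Stork's rule) should give the trans ring fusion, because the cis alternative with axial hydrogen would force the C6 methyl and C4 syn-diaxial; short exposure at −78 °C with limited lithium is meant to spare the ester and the aryl ether.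

Step 12
Reactants: 20 methyl 3-[(1R,2S,4aR,5S,6S,8aS)-5-(Ar*-methyl)-2-(2-hydroxypropan-2-yl)-5,6,8a-trimethyl-3-oxodecahydronaphthalen-1-yl]propanoate
Product: 21 methyl 3-[(1S,4aR,5S,6S,8aR)-5-(Ar*-methyl)-5,6,8a-trimethyl-3-oxo-2-(propan-2-ylidene)decahydronaphthalen-1-yl]propanoate
Conditions: TsOH·H2O (cat.), benzene, 60 °C
Reagents that add atoms: none
Why: Acid-catalysed dehydration of the tertiary β-ketol through the enol should give the conjugated, pulegone-type isopropylidene ketone, which is favoured over the isopropenyl isomer.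

Step 13
Reactants: 21 methyl 3-[(1S,4aR,5S,6S,8aR)-5-(Ar*-methyl)-5,6,8a-trimethyl-3-oxo-2-(propan-2-ylidene)decahydronaphthalen-1-yl]propanoate
Product: 22 methyl 3-[(1S,3R,4aR,5S,6S,8aR)-5-(Ar*-methyl)-3-hydroxy-5,6,8a-trimethyl-2-(propan-2-ylidene)decahydronaphthalen-1-yl]propanoate
Conditions: NaBH4, CeCl3·7H2O, MeOH, −20 °C
Reagents that add atoms: none
Why: Luche 1,2-reduction of the enone; axial hydride attack is expected to give the 3R carbinol shown, but either epimer serves because the centre is removed in step 14.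

Step 14
Reactants: 22 methyl 3-[(1S,3R,4aR,5S,6S,8aR)-5-(Ar*-methyl)-3-hydroxy-5,6,8a-trimethyl-2-(propan-2-ylidene)decahydronaphthalen-1-yl]propanoate
Product: 23 methyl 3-[(1S,4aR,5S,6S,8aR)-5-(Ar*-methyl)-5,6,8a-trimethyl-2-(propan-2-ylidene)decahydronaphthalen-1-yl]propanoate
Conditions: Et3SiH (5 equiv), BF3·OEt2 (2 equiv), CH2Cl2, −78 → −30 °C
Reagents that add atoms: none
Why: Ionic hydrogenation (reductive deoxygenation of an allylic alcohol): the Lewis acid ionises the carbinol to an allyl cation, and the silane should deliver hydride to the less hindered secondary ring terminus C3, leaving the tetrasubstituted exocyclic alkene.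

Step 15
Reactants: 23 methyl 3-[(1S,4aR,5S,6S,8aR)-5-(Ar*-methyl)-5,6,8a-trimethyl-2-(propan-2-ylidene)decahydronaphthalen-1-yl]propanoate
Product: 24 3-[(1S,4aR,5S,6S,8aR)-5-[(2-hydroxy-5-methoxy-3-methylphenyl)methyl]-5,6,8a-trimethyl-2-(propan-2-ylidene)decahydronaphthalen-1-yl]propanoic acid (target)
Conditions: LiOH·H2O, THF/MeOH/H2O, 50 °C (argon); then 1 M HCl to pH 4, 0 °C
Reagents that add atoms: lithium hydroxide, [Li+].[OH-]
Why: Saponification of the methyl ester with concurrent hydroxide cleavage of the aryl silyl ether; cold, mild acidification is chosen to avoid acid-induced lactonisation onto the tetrasubstituted alkene.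

Compound list
1 | 4-methoxy-2,6-dimethylphenol | COc1cc(C)c(O)c(C)c1 | starting material
2 | tert-butyl(4-methoxy-2,6-dimethylphenoxy)dimethylsilane | COc1cc(C)c(O[Si](C)(C)C(C)(C)C)c(C)c1 | intermediate
3 | [2-(bromomethyl)-4-methoxy-6-methylphenoxy](tert-butyl)dimethylsilane | COc1cc(C)c(O[Si](C)(C)C(C)(C)C)c(CBr)c1 | intermediate
4 | methyl 4-oxobutanoate | COC(=O)CCC=O | starting material
5 | methyl (4E)-6-oxohept-4-enoate | COC(=O)CC/C=C/C(C)=O | intermediate
6 | 2-methylcyclohexanone (racemic) | CC1CCCCC1=O | starting material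
7 | (1R)-N-(2-methylcyclohexylidene)-1-phenylethanamine (ring centre epimerising) | CC1CCCCC1=N[C@H](C)c1ccccc1 | intermediate (not isolated)
8 | methyl (4R)-4-[(1S)-1-methyl-2-{[(1R)-1-phenylethyl]imino}cyclohexyl]-6-oxoheptanoate | C1C(=N[C@H](C)c2ccccc2)[C@](C)([C@H](CCC(=O)OC)CC(C)=O)CCC1 | intermediate (not isolated)
9 | methyl (4R)-4-[(1S)-1-methyl-2-oxocyclohexyl]-6-oxoheptanoate | C1C(=O)[C@](C)([C@H](CCC(=O)OC)CC(C)=O)CCC1 | intermediate
10 | methyl (4R)-4-[(1S)-1-methyl-2-oxocyclohexyl]-5-(2-methyl-1,3-dioxolan-2-yl)pentanoate | C1C(=O)[C@](C)([C@H](CCC(=O)OC)CC2(C)OCCO2)CCC1 | intermediate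
11 | methyl (4R)-4-[(1S)-1-methyl-2-oxocyclohex-3-en-1-yl]-5-(2-methyl-1,3-dioxolan-2-yl)pentanoate | C1=CC(=O)[C@](C)([C@H](CCC(=O)OC)CC2(C)OCCO2)CC1 | intermediate
12 | methylzinc enolate (C2=C3) of methyl (4R)-4-[(1S,4S)-1,4-dimethyl-2-oxocyclohexyl]-5-(2-methyl-1,3-dioxolan-2-yl)pentanoate | C[Zn]OC1=C[C@@H](C)CC[C@@]1(C)[C@H](CCC(=O)OC)CC2(C)OCCO2 | intermediate (not isolated)
13 | methyl (4R)-4-[(1S,3R,4S)-3-(Ar*-methyl)-1,4-dimethyl-2-oxocyclohexyl]-5-(2-methyl-1,3-dioxolan-2-yl)pentanoate | COc1cc(C)c(O[Si](C)(C)C(C)(C)C)c(C[C@H]2C(=O)[C@](C)([C@H](CCC(=O)OC)CC3(C)OCCO3)CC[C@@H]2C)c1 | intermediate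
14 | methyl (4R)-4-[(1S,3S,4S)-3-(Ar*-methyl)-1,3,4-trimethyl-2-oxocyclohexyl]-5-(2-methyl-1,3-dioxolan-2-yl)pentanoate | COc1cc(C)c(O[Si](C)(C)C(C)(C)C)c(C[C@]2(C)C(=O)[C@](C)([C@H](CCC(=O)OC)CC3(C)OCCO3)CC[C@@H]2C)c1 | intermediate (not isolated)
15 | methyl (4R)-4-[(1S,3S,4S)-3-(Ar*-methyl)-1,3,4-trimethyl-2-oxocyclohexyl]-6-oxoheptanoate | COc1cc(C)c(O[Si](C)(C)C(C)(C)C)c(C[C@]2(C)C(=O)[C@](C)([C@H](CCC(=O)OC)CC(C)=O)CC[C@@H]2C)c1 | intermediate
16 | methyl (4R)-4-[(1S,3S,4S)-3-(Ar*-methyl)-1,3,4-trimethyl-2-oxocyclohexyl]-6-(pyrrolidin-1-yl)hept-6-enoate | COc1cc(C)c(O[Si](C)(C)C(C)(C)C)c(C[C@]2(C)C(=O)[C@](C)([C@H](CCC(=O)OC)CC(=C)N3CCCC3)CC[C@@H]2C)c1 | intermediate (not isolated)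
17 | methyl 3-[(1R,5S,6S,8aS)-5-(Ar*-methyl)-4a-hydroxy-5,6,8a-trimethyl-3-oxodecahydronaphthalen-1-yl]propanoate (either C4a epimer) | COc1cc(C)c(O[Si](C)(C)C(C)(C)C)c(C[C@]2(C)C3(O)CC(=O)C[C@@H](CCC(=O)OC)[C@]3(C)CC[C@@H]2C)c1 | intermediate (not isolated)
18 | methyl 3-[(1R,5S,6S,8aS)-5-(Ar*-methyl)-5,6,8a-trimethyl-3-oxo-1,2,3,5,6,7,8,8a-octahydronaphthalen-1-yl]propanoate | COc1cc(C)c(O[Si](C)(C)C(C)(C)C)c(C[C@]2(C)C3=CC(=O)C[C@@H](CCC(=O)OC)[C@]3(C)CC[C@@H]2C)c1 | intermediate
19 | methyl 3-[(1R,2S,5S,6S,8aS)-5-(Ar*-methyl)-2-(2-hydroxypropan-2-yl)-5,6,8a-trimethyl-3-oxo-1,2,3,5,6,7,8,8a-octahydronaphthalen-1-yl]propanoate | COc1cc(C)c(O[Si](C)(C)C(C)(C)C)c(C[C@]2(C)C3=CC(=O)[C@H](C(C)(C)O)[C@@H](CCC(=O)OC)[C@]3(C)CC[C@@H]2C)c1 | intermediate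
20 | methyl 3-[(1R,2S,4aR,5S,6S,8aS)-5-(Ar*-methyl)-2-(2-hydroxypropan-2-yl)-5,6,8a-trimethyl-3-oxodecahydronaphthalen-1-yl]propanoate | COc1cc(C)c(O[Si](C)(C)C(C)(C)C)c(C[C@]2(C)[C@H]3CC(=O)[C@H](C(C)(C)O)[C@@H](CCC(=O)OC)[C@]3(C)CC[C@@H]2C)c1 | intermediate
21 | methyl 3-[(1S,4aR,5S,6S,8aR)-5-(Ar*-methyl)-5,6,8a-trimethyl-3-oxo-2-(propan-2-ylidene)decahydronaphthalen-1-yl]propanoate | COc1cc(C)c(O[Si](C)(C)C(C)(C)C)c(C[C@]2(C)[C@H]3CC(=O)C(=C(C)C)[C@@H](CCC(=O)OC)[C@]3(C)CC[C@@H]2C)c1 | intermediate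
22 | methyl 3-[(1S,3R,4aR,5S,6S,8aR)-5-(Ar*-methyl)-3-hydroxy-5,6,8a-trimethyl-2-(propan-2-ylidene)decahydronaphthalen-1-yl]propanoate | COc1cc(C)c(O[Si](C)(C)C(C)(C)C)c(C[C@]2(C)[C@H]3C[C@@H](O)C(=C(C)C)[C@@H](CCC(=O)OC)[C@]3(C)CC[C@@H]2C)c1 | intermediate
23 | methyl 3-[(1S,4aR,5S,6S,8aR)-5-(Ar*-methyl)-5,6,8a-trimethyl-2-(propan-2-ylidene)decahydronaphthalen-1-yl]propanoate | COc1cc(C)c(O[Si](C)(C)C(C)(C)C)c(C[C@]2(C)[C@H]3CCC(=C(C)C)[C@@H](CCC(=O)OC)[C@]3(C)CC[C@@H]2C)c1 | intermediate
24 | 3-[(1S,4aR,5S,6S,8aR)-5-[(2-hydroxy-5-methoxy-3-methylphenyl)methyl]-5,6,8a-trimethyl-2-(propan-2-ylidene)decahydronaphthalen-1-yl]propanoic acid | COc1cc(C)c(O)c(C[C@]2(C)[C@H]3CCC(=C(C)C)[C@@H](CCC(=O)O)[C@]3(C)CC[C@@H]2C)c1 | target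

Total step count: 15. Longest linear sequence: 13 steps (steps 3–15, from methyl 4-oxobutanoate 4).

Steps most likely to fail

1. Step 9 (key step). The aldol addition may be unable to engage a carbonyl flanked by two quaternary carbons, so that retro-aldol outruns dehydration and the diketone is returned or diverted. The fallback replaces equilibrating amine catalysis by kinetic, irreversible C–C bond formation. It sets out from 15: LDA and TMSCl at −78 °C should give the kinetic trimethylsilyl enol ether F1 of the methyl ketone (the ring ketone has no α-hydrogen). TiCl4 in CH2Cl2 at −78 °C then effects an intramolecular Mukaiyama aldol addition to give aldol adduct 17, this time isolated. Dehydration with the Burgess reagent (or catalytic TsOH) rejoins the route at 18.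

2. Step 4. The aza-ene Michael addition may stall with a β-substituted enone, the imine then decomposing or reacting with poor facial and simple diastereoselection. The fallback uses a doubly activated acceptor and later excises the extra acyl group. It sets out from 4 and 6: Knoevenagel condensation of 4 with pentane-2,4-dione (piperidinium acetate) gives alkylidene diketone F2. Its reaction with imine 7 (from 6, as in step 4) gives adduct imine F3, which is hydrolysed with aqueous acetic acid to triketo ester F4. Retro-Claisen deacetylation (K2CO3, MeOH, 0 °C) then comes back to the route at 9.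

3. Step 14. Hydride may be delivered to the tertiary terminus of the allyl cation, or the cation may lose a proton, giving alkene-transposed or diene products. The fallback removes the C3 oxygen through an enol triflate and not through a cation. It sets out from 21: kinetic enolisation toward C4 (KHMDS, THF, −78 °C) and trapping with PhNTf2 give dienyl triflate F5. Palladium-catalysed formate reduction (Pd(OAc)2, PPh3, HCO2H, Bu3N, DMF, 60 °C) gives diene F6, which is also the product of the elimination side path of step 14. Diimide (2-nitrobenzenesulfonylhydrazide, Et3N, rt) should saturate only the disubstituted C3=C4 bond and comes back to the route at 23.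

Further compounds
F1 | step 9 | methyl (4R)-4-[(1S,3S,4S)-3-(Ar*-methyl)-1,3,4-trimethyl-2-oxocyclohexyl]-6-(trimethylsilyloxy)hept-6-enoate | COc1cc(C)c(O[Si](C)(C)C(C)(C)C)c(C[C@]2(C)C(=O)[C@](C)([C@H](CCC(=O)OC)CC(=C)O[Si](C)(C)C)CC[C@@H]2C)c1
F2 | step 4 | methyl 5-acetyl-6-oxohept-4-enoate | COC(=O)CCC=C(C(C)=O)C(C)=O
F3 | step 4 | methyl (4R)-5-acetyl-4-[(1S)-1-methyl-2-{[(1R)-1-phenylethyl]imino}cyclohexyl]-6-oxoheptanoate | C1C(=N[C@H](C)c2ccccc2)[C@](C)([C@H](CCC(=O)OC)C(C(C)=O)C(C)=O)CCC1
F4 | step 4 | methyl (4R)-5-acetyl-4-[(1S)-1-methyl-2-oxocyclohexyl]-6-oxoheptanoate | C1C(=O)[C@](C)([C@H](CCC(=O)OC)C(C(C)=O)C(C)=O)CCC1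
F5 | step 14 | C3 enol triflate of 21 (C3=C4 double bond, C3–OSO2CF3; stereocentres as in 21) | COc1cc(C)c(O[Si](C)(C)C(C)(C)C)c(C[C@]2(C)[C@H]3C=C(OS(=O)(=O)C(F)(F)F)C(=C(C)C)[C@@H](CCC(=O)OC)[C@]3(C)CC[C@@H]2C)c1
F6 | step 14 | 3,4-didehydro derivative of 23 (C3=C4 double bond conjugated with the isopropylidene; stereocentres as in 23) | COc1cc(C)c(O[Si](C)(C)C(C)(C)C)c(C[C@]2(C)[C@H]3C=CC(=C(C)C)[C@@H](CCC(=O)OC)[C@]3(C)CC[C@@H]2C)c1
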